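**Strategy.** The oxepine ring is dissected at its two C–C bonds to the γ-pyrone: C3–CH2 and C2–C1' (ring B). Both are made in the last step by a palladium/norbornene relay that joins two fragments of similar size, a 2-iodopyranochromone (rings A and C, fully substituted) and the aryl enol ether ArO–C(=CMe2)–CH2Br (ring B). The step exploits the vicinal C2(–I)/C3(–H) pair of the pyrone C2=C3 bond, the allylic CH2Br carbon and the electron-rich ring B C–H para to a methoxy group. C3 is alkylated, then C2 is arylated, which closes the seven-membered ring (C2, C3, CH2, C(=CMe2), O, C2', C1') and gives the target directly.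

Key step: step 10

Remark: the target has no stereocentre, and its exocyclic C=CMe2 bond carries two identical methyl groups, so no stereodescriptor arises. C2, C3 and C4 denote the pyrone carbons of the chromen-4-one, and primed numbers denote ring B.

**Step 1**
Reactants: 1 1-(2,4-dihydroxy-6-methoxyphenyl)ethanone; 2 3-methylbut-2-enal
Product: 3 1-(5-hydroxy-7-methoxy-2,2-dimethyl-2H-chromen-6-yl)ethanone
Conditions: ethylenediammonium diacetate (10 mol%), toluene, 110 °C, Dean–Stark trap
Reagents that add atoms: none
Why: Knoevenagel-type condensation of the enal at the ring carbon between the two free hydroxyls, followed by oxa-6π electrocyclisation (formal [3+3] chromene annulation), should close the pyran through the non-chelated para oxygen, as with resacetophenone, because the ortho hydroxyl stays locked in its hydrogen bond to the acetyl group.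

**Step 2**
Reactants: 3 1-(5-hydroxy-7-methoxy-2,2-dimethyl-2H-chromen-6-yl)ethanone; 4 1-bromo-3-methylbut-2-ene
Product: 5 1-[7-methoxy-2,2-dimethyl-5-(3-methylbut-2-enyloxy)-2H-chromen-6-yl]ethanone
Conditions: K2CO3, DMF, 60 °C
Reagents that add atoms: none
Why: Williamson etherification of the single remaining phenol, whose hydrogen bond to the acetyl group is broken by carbonate in DMF, installs the prenyl ether needed for the rearrangement.

**Step 3**
Reactants: 5 1-[7-methoxy-2,2-dimethyl-5-(3-methylbut-2-enyloxy)-2H-chromen-6-yl]ethanone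
Product: 7 1-[5-hydroxy-7-methoxy-2,2-dimethyl-8-(3-methylbut-2-enyl)-2H-chromen-6-yl]ethanone, via ortho-dienone 6 (not isolated)
Conditions: N,N-diethylaniline, 190 °C, argon, sealed tube
Reagents that add atoms: none
Why: In this para-Claisen–Cope rearrangement both ortho carbons of the aryl prenyl ether are substituted, so the [3,3] shift gives a non-enolisable ortho-dienone (6 is drawn for attack at the acetyl-bearing carbon; the other ortho-dienone leads to the same result) that relays the group by a Cope shift to the free para carbon, where tautomerisation restores the phenol and the double allylic inversion returns the linear 3-methylbut-2-enyl group.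

**Step 4**
Reactants: 7 1-[5-hydroxy-7-methoxy-2,2-dimethyl-8-(3-methylbut-2-enyl)-2H-chromen-6-yl]ethanone
Product: 9 5-methoxy-8,8-dimethyl-6-(3-methylbut-2-enyl)-4H,8H-pyrano[2,3-h]chromen-4-one, via enaminone 8 (not isolated)
Conditions: DMF-DMA (3 equiv), toluene, 100 °C; then AcOH, 80 °C
Reagents that add atoms: N,N-dimethylformamide dimethyl acetal, COC(OC)N(C)C
Why: Enaminone formation at the methyl ketone followed by acid-promoted intramolecular oxa-Michael addition of the ortho phenol and loss of dimethylamine is the standard route to 2,3-unsubstituted chromones, and acetic acid is mild enough for the chromene and prenyl groups.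

**Step 5**
Reactants: 9 5-methoxy-8,8-dimethyl-6-(3-methylbut-2-enyl)-4H,8H-pyrano[2,3-h]chromen-4-one
Product: 11 2-iodo-5-methoxy-8,8-dimethyl-6-(3-methylbut-2-enyl)-4H,8H-pyrano[2,3-h]chromen-4-one, via bis(chromon-2-yl)zinc 10 (not isolated)
Conditions: TMP2Zn·2MgCl2·2LiCl (0.55 equiv), THF, −30 to 0 °C; then I2 (1.2 equiv), THF, 0 °C
Reagents that add atoms: iodine, II
Why: In this Lewis-acid-triggered zincation, MgCl2 bound to the pyrone carbonyl blocks carbonyl-directed metalation at C3 and makes the ring pyrylium-like, so the hindered zinc amide should remove the C2–H next to the ring oxygen, and iodinolysis of the C–Zn bond gives the 2-iodide without touching the alkenes.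

**Step 6**
Reactants: 12 3,4-dimethoxyphenol; 13 ethyl 2-diazo-2-(diethoxyphosphoryl)acetate
Product: 14 ethyl 2-(diethoxyphosphoryl)-2-(3,4-dimethoxyphenoxy)acetate
Conditions: Rh2(OAc)4 (1 mol%), toluene, 80 °C
Reagents that add atoms: none
Why: Rhodium-carbenoid O–H insertion into the phenol is faster than attack on the electron-rich ring and delivers the α-aryloxy phosphonoacetate in one step.

**Step 7**
Reactants: 14 ethyl 2-(diethoxyphosphoryl)-2-(3,4-dimethoxyphenoxy)acetate; 15 acetone
Product: 16 ethyl 2-(3,4-dimethoxyphenoxy)-3-methylbut-2-enoate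
Conditions: NaH, THF, 0 °C; then 15 (5 equiv), 0 to 65 °C
Reagents that add atoms: none
Why: Horner–Wadsworth–Emmons olefination of acetone by the sodium salt of the α-aryloxy phosphonate forms the tetrasubstituted enol ether double bond, which needs no geometry control because the new alkene carbon carries two methyl groups.

**Step 8**
Reactants: 16 ethyl 2-(3,4-dimethoxyphenoxy)-3-methylbut-2-enoate
Product: 17 2-(3,4-dimethoxyphenoxy)-3-methylbut-2-en-1-ol
Conditions: DIBAL-H (2.4 equiv), CH2Cl2, −78 °C; aqueous Rochelle salt work-up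
Reagents that add atoms: none
Why: DIBAL-H reduction of the conjugated ester at low temperature gives the allylic alcohol without reducing or isomerising the tetrasubstituted enol ether.

**Step 9**
Reactants: 17 2-(3,4-dimethoxyphenoxy)-3-methylbut-2-en-1-ol
Product: 18 4-[(1-bromo-3-methylbut-2-en-2-yl)oxy]-1,2-dimethoxybenzene
Conditions: CBr4, PPh3, CH2Cl2, −20 to 0 °C; filtration through basic alumina, used at once
Reagents that add atoms: carbon tetrabromide, BrC(Br)(Br)Br
Why: Appel bromination proceeds under neutral conditions by SN2 displacement of the alkoxyphosphonium ion at the primary carbon, which avoids acid that would hydrolyse the enol ether, and the bromide is used at once because it can ionise.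

**Step 10**
Reactants: 11 2-iodo-5-methoxy-8,8-dimethyl-6-(3-methylbut-2-enyl)-4H,8H-pyrano[2,3-h]chromen-4-one; 18 4-[(1-bromo-3-methylbut-2-en-2-yl)oxy]-1,2-dimethoxybenzene
Product: 20 CNP0192589.0, via chromon-2-ylpalladium iodide 19 (not isolated)
Conditions: Pd(OAc)2 (10 mol%), tri(2-furyl)phosphine (22 mol%), norbornene (2 equiv), Cs2CO3 (3 equiv), CsOPiv (0.3 equiv), MeCN, 85 °C, 18 added by syringe pump over 6 h
Reagents that add atoms: none
Why: Proposed new method: zerovalent palladium inserts into the C2–I bond of 11, norbornene inserts and the resulting alkylpalladium palladates C3–H to a five-membered palladacycle of divalent palladium, which adds the primary allylic C–Br bond of 18 (tetravalent palladium) and reductively eliminates to form the C3–CH2 bond; norbornene extrusion then gives the chromon-2-ylpalladium iodide 19, which palladates the tethered ring B C–H by carbonate/pivalate-assisted concerted metalation–deprotonation and reductively eliminates to form the C2–C1' bond. The closest known reaction type is the palladium/norbornene (Catellani-type) ortho-alkylation/ipso direct arylation annulation of aryl and alkenyl iodides with bromoalkyl-tethered arenes, which is known for six- and seven-membered rings; an allylic bromide as the alkylating partner and a 2-iodochromone as the iodide are the untested elements. The first bond is made intermolecularly, and the seven-membered oxepine ring is closed by the second through an eight-membered palladacycle and C–C reductive elimination. No stereocentre is formed, and the tetrasubstituted enol ether is carried in intact, so the exocyclic position of its double bond is not at stake. The step needs alkylation at C3 before arylation at C2 (secured because only the norbornyl palladacycle reaches C3–H, while the ring oxygen on the other flank leaves no second C–H), arylation at the ring B C–H para to a methoxy group and not at the one between two oxygens (less hindered and more nucleophilic), and oxidative addition of zerovalent palladium to the C–I bond of the β-iodoenone faster than ionisation of the allylic bromide (slow addition of 18, whose tetrasubstituted alkene binds zerovalent palladium poorly).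

**Compound list**

1 | 1-(2,4-dihydroxy-6-methoxyphenyl)ethanone | CC(=O)c1c(O)cc(O)cc1OC | starting material
2 | 3-methylbut-2-enal | CC(C)=CC=O | starting material
3 | 1-(5-hydroxy-7-methoxy-2,2-dimethyl-2H-chromen-6-yl)ethanone | CC(=O)c1c(O)c2C=CC(C)(C)Oc2cc1OC | intermediate
4 | 1-bromo-3-methylbut-2-ene | CC(C)=CCBr | starting material
5 | 1-[7-methoxy-2,2-dimethyl-5-(3-methylbut-2-enyloxy)-2H-chromen-6-yl]ethanone | CC(=O)c1c(OCC=C(C)C)c2C=CC(C)(C)Oc2cc1OC | intermediate
6 | 6-acetyl-7-methoxy-2,2-dimethyl-6-(2-methylbut-3-en-2-yl)-2H-chromen-5(6H)-one (ortho-dienone) | CC(=O)C1(C(C)(C)C=C)C(OC)=CC2=C(C=CC(C)(C)O2)C1=O | intermediate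
7 | 1-[5-hydroxy-7-methoxy-2,2-dimethyl-8-(3-methylbut-2-enyl)-2H-chromen-6-yl]ethanone | CC(=O)c1c(O)c2C=CC(C)(C)Oc2c(CC=C(C)C)c1OC | intermediate
8 | (E)-3-(dimethylamino)-1-[5-hydroxy-7-methoxy-2,2-dimethyl-8-(3-methylbut-2-enyl)-2H-chromen-6-yl]prop-2-en-1-one | CN(C)/C=C/C(=O)c1c(O)c2C=CC(C)(C)Oc2c(CC=C(C)C)c1OC | intermediate
9 | 5-methoxy-8,8-dimethyl-6-(3-methylbut-2-enyl)-4H,8H-pyrano[2,3-h]chromen-4-one | O=c1ccoc2c1c(OC)c(CC=C(C)C)c1OC(C)(C)C=Cc21 | intermediate
10 | bis[5-methoxy-8,8-dimethyl-6-(3-methylbut-2-enyl)-4-oxo-4H,8H-pyrano[2,3-h]chromen-2-yl]zinc | [Zn](c1cc(=O)c2c(OC)c(CC=C(C)C)c3OC(C)(C)C=Cc3c2o1)c1cc(=O)c2c(OC)c(CC=C(C)C)c3OC(C)(C)C=Cc3c2o1 | intermediate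
11 | 2-iodo-5-methoxy-8,8-dimethyl-6-(3-methylbut-2-enyl)-4H,8H-pyrano[2,3-h]chromen-4-one | O=c1cc(I)oc2c1c(OC)c(CC=C(C)C)c1OC(C)(C)C=Cc21 | intermediate
12 | 3,4-dimethoxyphenol | COc1ccc(O)cc1OC | starting material
13 | ethyl 2-diazo-2-(diethoxyphosphoryl)acetate | CCOC(=O)C(=[N+]=[N-])P(=O)(OCC)OCC | starting material
14 | ethyl 2-(diethoxyphosphoryl)-2-(3,4-dimethoxyphenoxy)acetate | CCOC(=O)C(Oc1ccc(OC)c(OC)c1)P(=O)(OCC)OCC | intermediate
15 | acetone | CC(C)=O | starting material
16 | ethyl 2-(3,4-dimethoxyphenoxy)-3-methylbut-2-enoate | CCOC(=O)C(Oc1ccc(OC)c(OC)c1)=C(C)C | intermediate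
17 | 2-(3,4-dimethoxyphenoxy)-3-methylbut-2-en-1-ol | OCC(Oc1ccc(OC)c(OC)c1)=C(C)C | intermediate
18 | 4-[(1-bromo-3-methylbut-2-en-2-yl)oxy]-1,2-dimethoxybenzene | BrCC(Oc1ccc(OC)c(OC)c1)=C(C)C | intermediate
19 | {3-[2-(3,4-dimethoxyphenoxy)-3-methylbut-2-enyl]-5-methoxy-8,8-dimethyl-6-(3-methylbut-2-enyl)-4-oxo-4H,8H-pyrano[2,3-h]chromen-2-yl}palladium iodide (ligands omitted) | O=c1c(CC(Oc2ccc(OC)c(OC)c2)=C(C)C)c([Pd]I)oc2c1c(OC)c(CC=C(C)C)c1OC(C)(C)C=Cc21 | intermediate
20 | CNP0192589.0 (5,4',5'-trimethoxy-6-prenyl-7,8-(2,2-dimethylpyrano)flavone whose C3 and 2'-oxygen are bridged by CH2–C(=CMe2)) | COc1cc2OC(=C(C)C)Cc3c(-c2cc1OC)oc1c4C=CC(C)(C)Oc4c(CC=C(C)C)c(OC)c1c3=O | target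

**Step count and risks**

Total step count: 10. Longest linear sequence: 6 steps (steps 1, 2, 3, 4, 5 and 10); the ring B branch (steps 6 to 9) joins at step 10.

Steps most likely to fail:

1. Step 10 (Proposed new method). Zerovalent palladium may ionise the allylic bromide to an allylpalladium species and so be withdrawn from the cycle. Carboxylate or carbonate may displace iodide at C2 by addition–elimination. Norbornene extrusion may be slow with only one flanking carbon substituent. The eight-membered palladacycle needed for the closing C–H arylation may form too slowly. The fallback uses known reaction types only; it sets out from 9 and 18 and returns at 20. Carbonyl-directed C3 zincation of 9 with TMPZnCl·LiCl (THF, 25 °C) gives the chromon-3-ylzinc chloride F1. Negishi-type allylation with 18 (Pd(PPh3)4, 5 mol%, THF, 25 °C), in which the aryl group is delivered to the unhindered CH2 terminus, gives the 3-[2-(3,4-dimethoxyphenoxy)-3-methylbut-2-enyl]chromone F2. C2 zincation under the conditions of step 5 gives the bis(3-alkylchromon-2-yl)zinc F3, and iodine converts it into the 2-iodo-3-alkylchromone F4. Intramolecular direct arylation (Pd(OAc)2, PCy3·HBF4, K2CO3, pivalic acid, DMA, 110 °C) then closes the oxepine to 20.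

2. Step 3. At 190 °C the ortho-dienone may lose the prenyl group as isoprene, transfer or lose its acetyl group, or the chromene may open by retro-electrocyclisation before the Cope shift. The fallback sets out from 3 and returns at 7. Iodination of 3 with N-iodosuccinimide (MeCN, 0 °C) at the only free ring carbon, para to the phenol, gives 1-(5-hydroxy-8-iodo-7-methoxy-2,2-dimethyl-2H-chromen-6-yl)ethanone F5. Stille coupling with tributyl(3-methylbut-2-enyl)stannane (Pd(PPh3)4, DMF, 80 °C) should then give the linear prenyl compound 7.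

3. Step 1. The condensation may take place at the ring carbon between the hydroxyl and the methoxy group, or the pyran may close through the chelated oxygen, giving isomeric chromenes. The fallback sets out from 1 and returns at 3. Selective alkylation of the non-chelated para hydroxyl with 3-chloro-3-methylbut-1-yne (K2CO3, KI, CuI as catalyst, acetone, 56 °C) gives 1-[2-hydroxy-6-methoxy-4-(2-methylbut-3-yn-2-yloxy)phenyl]ethanone F6. Thermal propargyl Claisen rearrangement, 1,5-hydrogen shift and oxa-6π closure (N,N-diethylaniline, 180 °C) give 3. Closure through the para oxygen is then fixed by construction, and the chelated hydroxyl directs the [3,3] shift to the carbon between the two oxygens.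

**Further compounds**

F1 | step 10 | [5-methoxy-8,8-dimethyl-6-(3-methylbut-2-enyl)-4-oxo-4H,8H-pyrano[2,3-h]chromen-3-yl]zinc chloride | O=c1c([Zn]Cl)coc2c1c(OC)c(CC=C(C)C)c1OC(C)(C)C=Cc21
F2 | step 10 | 3-[2-(3,4-dimethoxyphenoxy)-3-methylbut-2-enyl]-5-methoxy-8,8-dimethyl-6-(3-methylbut-2-enyl)-4H,8H-pyrano[2,3-h]chromen-4-one | O=c1c(CC(Oc2ccc(OC)c(OC)c2)=C(C)C)coc2c1c(OC)c(CC=C(C)C)c1OC(C)(C)C=Cc21
F3 | step 10 | bis{3-[2-(3,4-dimethoxyphenoxy)-3-methylbut-2-enyl]-5-methoxy-8,8-dimethyl-6-(3-methylbut-2-enyl)-4-oxo-4H,8H-pyrano[2,3-h]chromen-2-yl}zinc | [Zn](c1oc2c3C=CC(C)(C)Oc3c(CC=C(C)C)c(OC)c2c(=O)c1CC(Oc1ccc(OC)c(OC)c1)=C(C)C)c1oc2c3C=CC(C)(C)Oc3c(CC=C(C)C)c(OC)c2c(=O)c1CC(Oc1ccc(OC)c(OC)c1)=C(C)C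
F4 | step 10 | 3-[2-(3,4-dimethoxyphenoxy)-3-methylbut-2-enyl]-2-iodo-5-methoxy-8,8-dimethyl-6-(3-methylbut-2-enyl)-4H,8H-pyrano[2,3-h]chromen-4-one | O=c1c(CC(Oc2ccc(OC)c(OC)c2)=C(C)C)c(I)oc2c1c(OC)c(CC=C(C)C)c1OC(C)(C)C=Cc21
F5 | step 3 | 1-(5-hydroxy-8-iodo-7-methoxy-2,2-dimethyl-2H-chromen-6-yl)ethanone | CC(=O)c1c(O)c2C=CC(C)(C)Oc2c(I)c1OC
F6 | step 1 | 1-[2-hydroxy-6-methoxy-4-(2-methylbut-3-yn-2-yloxy)phenyl]ethanone | CC(=O)c1c(O)cc(OC(C)(C)C#C)cc1OC
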